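I read this flask at 40 min, and I want to know how far the coupling partner has by then turned each mirror-image substrate into its product on the single-handed free catalyst.

the same everywhere: left-handed substrate 0.050 M; right-handed substrate 0.050 M; free catalyst 0.25 mM; added ligand 0.43 mM

| flask | coupling partner | protic impurity | remark | time |
|---|---|---|---|---|
| green | 0.10 M | 1 mM | run made earlier |  |
| blue | 0.22 M | 1 mM | run made earlier |  |
| flask | 0.150 M | 1.00 mM |  | 40 min |

| run | time / min | left-handed substrate / % | right-handed substrate / % |
|---|---|---|---|
| green | 2.00 | 50.8 | 49.9 |
| green | 3.00 | 50.1 | 50.1 |
| green | 5.00 | 47.7 | 48.2 |
| green | 8.00 | 47.5 | 47.4 |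
| green | 15.0 | 43.8 | 45.2 |
| green | 25.0 | 42.0 | 44.5 |
| blue | 2.00 | 49.3 | 49.0 |
| blue | 3.00 | 47.2 | 52.1 |
| blue | 5.00 | 46.1 | 47.8 |
| blue | 8.00 | 44.5 | 48.6 |
| blue | 15.0 | 39.9 | 45.5 |
| blue | 25.0 | 34.4 | 41.4 |

(scatter of a reading: 1 percentage point)

- free catalyst is single-handed; left-handed substrate and right-handed substrate are mirror images of each other, charged as a racemate, each of them at the stated concentration
- the earlier runs were read with a standard deviation of 1 percentage point
- an excess is below zero if the other one leads

* part of the left-handed substrate and right-handed substrate charged together that has reacted at 40 min
* excess of left-handed product over right-handed product in the product at 40 min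
* excess of right-handed substrate over left-handed substrate among what is left of the two at 40 min

I treat each substrate as a decaying signal, so ln(charged share / remaining share) at the last reading is elapsed time over time constant. For the left-handed substrate, dividing this by the time and by the charged [coupling partner] gives a constant a, and the two runs give it separately:

green: a = 0.0697 /M/min
blue: a = 0.0680 /M/min

The two runs, with different [coupling partner], give nearly the same a, so the decay up to the last reading scales with the charged [coupling partner], and I take the mean, 0.0689 /M/min. One end point per run does not show that the decay stays exponential: holding a[coupling partner] at its charged value, a pseudo-first-order decay, is my assumption. In this flask the left-handed time constant 1/(a[coupling partner]) is 96.8 min.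

The right-handed substrate needs the selectivity factor s, and here the two ways part:

green: s = 1.50
blue: s = 1.98

Green's right-handed substrate has fallen 5.5 percentage points and blue's 8.6 points, so a scatter of 1 point weighs heavier on green. I therefore carry blue's value as s, the ratio ln(left-handed remaining)/ln(right-handed remaining), and I assume it does not move with the partner. The right-handed clock then runs s times slower. For this flask:

x = a[coupling partner]t = 0.413
left-handed remaining = exp(−x) = 66.2% of its charge
right-handed remaining = exp(−x/s) = 81.2% of its charge
c = 26.3%, eP = 28.5%, eS = 10.2%

The forecast differs from my reckoning: it says c = 26.5%, eP = 19%, eS = 6.8%, on the ground that “Selectivity therefore rises with partner”.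

The flask gives c = 24.9%, eP = 31.4%, eS = 10.4%.

    2 free catalyst → spent catalyst (k = 132 /M/min)
    free catalyst + added ligand ⇌ idle complex, settled at all times (K = 18000 /M)
    coupling partner + free catalyst + right-handed substrate → free catalyst + right-handed product (k = 761 /M²/min)
    coupling partner + protic impurity → quenched reagent (k = 21.2 /M/min)
    coupling partner + free catalyst + left-handed substrate → free catalyst + left-handed product (k = 1610 /M²/min)

This flask keeps 67% of its left-handed substrate and 83% of its right-handed substrate, and the ratio of their logarithms gives s = 2.12, where I carried 1.98. The same reckoning goes to the neighbouring flask charged with 0.60 M of coupling partner, its other charges and the time as in this flask: x = 1.65, so I expect c = 68.7%, eP = 17.7%, eS = 38.7%. That neighbour ends at c = 67.1%, eP = 19.9%, eS = 40.5%.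

Readings and results were computed on assumed constants; the scatter is artificial.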